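## Structural features

The target is a sesquiterpenoid diester. A trans-fused decalin (eremophilane numbering: ring A = C1, C2, C3, C4, C5, C10; ring B = C5, C6, C7, C8, C9, C10) is joined through the C3 oxygen to a (2Z,4S)-4-acyloxyhex-2-enoyl chain, whose own oxygen carries a (Z)-hex-2-enoyl group. Five stereocentres are contiguous in the bicycle (C3–C4–C5–C10–C9) and read 3R,4R,5R,9S,10R from the SMILES. In the chair–chair decalin this means an equatorial 3α ester oxygen, an equatorial 4β methyl cis to the axial 5β methyl on the quaternary fusion carbon, an axial 10α hydrogen anti to that methyl, and an equatorial 9α hydroxyl. A sixth, isolated centre (S) lies in the side chain. Ring B carries a tetrasubstituted isopropylidene at C7, cross-conjugated to the C8 ketone, which is flanked by the C9 carbinol (an α-ketol). The fragile parts are the two Z enoates (Z to E isomerisation, conjugate addition), the γ-acyloxy enoate (elimination, acyl shift), the α-ketol (epimerisation or ketol shift under base) and the exocyclic enone (double-bond migration under acid). The real difficulty is the congested C4–C5–C10 array around a quaternary carbon in a trans-decalin, which has to appear with the right oxidation level at C3, C8 and C9 and in one enantiomeric series. The key step uses three features at once: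
- the vicinal C8 ketone and C9 carbinol of ring B are what a chelated 1,2-dicarbonyl leaves after attack at its aldehyde carbon;
- the anti C5 methyl and H10 are what anti addition across an E trisubstituted C5=C10 alkene gives;
- the C3 oxygen next to the C4 methyl in ring A is what a chloroalkene leaves after closing onto a cation and being hydrolysed.

## Logic of the disconnections

27 ⇒ 26. The O–Si bond at C9 is the only bond cut. The C9 hydroxyl is kept masked until the end because it would compete with the C3 hydroxyl in the acylation. The gain is a single free hydroxyl in every earlier intermediate. The demand is a desilylation that is neither basic nor strongly acidic, so that the Z enoates and the γ-acyloxy ester are left alone.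

26 ⇒ 25. No skeletal bond is cut; both Z alkenes are traced back to alkynes. Ynoates have no geometry to lose during esterification, and one operation sets both Z double bonds. The demand is a semihydrogenation that stops at the alkene and leaves the tetrasubstituted enone untouched.

25 ⇒ 16 + 24. The acyl–oxygen bond at C3 is cut. This splits the molecule into the bicyclic core and the complete side-chain acid, so the route is convergent. The demand is an esterification of a hindered equatorial alcohol with a base-sensitive ynoic acid under mild activation.

24 ⇒ 23 ⇒ 21 + 22, and 21 ⇒ 17. Cut in turn are the tert-butyl C–O bond, the inner acyl–oxygen bond and the bond between the alkyne terminus and the carboxyl carbon. The carboxyl must be masked while the carbinol is acylated, and acid-labile masking spares the inner propargylic ester. The side chain reduces to a commercial enantiopure alkynol and a commercial ynoic acid. The demand is C-acylation of an acetylide without O-acylation, and amine exposure short enough to avoid isomerising the γ-oxygenated ynoates.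

16 ⇒ 15 ⇒ 14. The C3–H bond (reduction retron) and the O–Si bond are cut. C3 leaves the key step as a ketone, so the carbinol must come from reduction. Hydride has to arrive on the β face, along the axial trajectory that is syn to the C5 methyl and that small hydride reagents avoid. The demand is therefore a reagent-controlled, chemoselective reduction, for which an enzyme is chosen.

14 ⇒ 13. The C9–C10 bond (ring B) and the C4–C5 bond (ring A) are cut, and the C3 ketone is traced to a chloroalkene plus water. Both rings and four stereocentres disappear, leaving an achiral chain that already holds all fifteen carbons and the C8/C9 oxygens. The demand is one enantioface at C9, chair–chair folding, and cation capture faster than proton loss. The descriptors of 13 and 14 were checked against 27 and are consistent: 9α is equatorial, the fusion is trans, and the Z chloroalkene has its methyl trans to the chain.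

13 ⇒ 11 ⇒ 10. The C9 aldehyde is traced to a halomethyl ketone, and the C8–C9 bond is cut to an ester plus a one-carbon carbenoid. Any route through a cationic C9 species (a thionium ion, an acid-released aldehyde) would let the C5=C10 alkene cyclise early and without enantiocontrol. Both forward steps are therefore anionic or neutral. The demand is single addition to a hindered ester and a non-acidic oxidation.

10 ⇒ 9 ⇒ 6 + 7. The C6–C7 bond is cut. The tetrasubstituted enoate is traced to its β,γ-isomer, which is the product of α-alkylation of a dienolate by an allylic bromide. The chain is divided into a C5 ester and a C10 bromide. The demand is α- over γ-alkylation, direct substitution without allylic transposition, and an equilibrium that favours the conjugated alkene; C6 is never carbonyl-acidified, so the skipped diene should stay in place.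

6 ⇒ 5 ⇒ 4. The C–Br bond and then the C–O bond at C6 are cut, which leaves a simple gem-dimethyl alkene. The demand is allylic oxidation of the E methyl of the electron-rich alkene in preference to the allylic positions of the deactivated chloroalkene.

4 ⇒ 1 + 2. The C2–C3 bond is cut, as a coupling between an sp3 zinc reagent and one C–Cl bond of a 1,1-dichloroalkene. Exactly one palladium coupling may take place at this carbon, and it must replace the chlorine trans to the methyl. A second coupling there would delete the chlorine that the terminator needs. The gain is two commercial fragments and a chloroalkene geometry fixed by the catalyst.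

## Other disconnections considered

Alternative 1: The cut removes C5–C6 and C7–C8 of ring B. Ring A remains as a cyclohexene whose C10=C5 double bond is extended by a C9=C8 silyl enol ether, tert-butyl[(E)-2-{(3R,4R)-4-[(4-methoxybenzyl)oxy]-2,3-dimethylcyclohex-1-en-1-yl}ethenyloxy]dimethylsilane A1, and the dienophile is methyl acrylate A2. Forward, a thermal [4+2] cycloaddition, or its stepwise vinylogous Mukaiyama–Michael and aldol variant, would give the octalin methyl 3-(4-methoxybenzyloxy)-8-(tert-butyldimethylsilyloxy)-12,13-dinoreremophil-9-en-11-oate A3.
- In its favour: the reaction class is well understood, and the 1-oxygenated diene directs the ester to C7, next to the C8 oxygen. Attack on C5 anti to the C4 methyl would give the cis-vicinal methyl pair. The remaining C9=C10 alkene could later be hydroborated from the face away from the C5 methyl, which would install 10α-H and 9α-OH together.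
- Against it here: the diene terminus C5 is fully substituted, so the s-cis conformer is strained and the cycloaddition should be slow. A1 needs its own enantioselective synthesis of C3 and C4. A3 lacks the two methyl carbons of the isopropylidene, has C8 at the alcohol level and the C7 substituent at the ester level. Double methyl addition, dehydration toward C7=C11, oxidation at C8, hydration of C9=C10 and two deprotections would have to follow.
- Comparison: on certainty of mechanism this alternative is the better of the two, because its key step is known chemistry and step 8 is not. On C4/C5 relative configuration it is the equal of the chosen plan. It sets only C5 of the target centres in its key step, against four in step 8. On step economy it is behind, because 13 already contains every carbon and the full C8/C9 oxidation pattern.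

Alternative 2: The cut removes C5–C10, C6–C7 and C8–C9. This leaves the 1,7-enyne boronate 2-[(5R,6R)-5-[(4-methoxybenzyl)oxy]-6,7-dimethyloct-7-en-1-yn-1-yl]-4,4,5,5-tetramethyl-1,3,2-dioxaborolane A4 and the alkyne 2-methylbut-3-yn-2-ol A5. Forward, a cationic monovalent rhodium catalyst with an axially chiral bisphosphine would join them in a [2+2+2] cycloaddition to the cyclohexadiene 3-(4-methoxybenzyloxy)-9-(4,4,5,5-tetramethyl-1,3,2-dioxaborolan-2-yl)eremophila-7,9-dien-11-ol A6.
- In its favour: three carbon–carbon bonds and both rings form in one catalytic, convergent step with no stoichiometric by-product. The boron at C9 is a latent oxygen on the right carbon, and the tertiary C11 alcohol is a latent isopropylidene.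
- Against it here: the quaternary C5 has to come from a 1,1-disubstituted alkene of a 1,7-enyne, under diastereocontrol from C4. The regiochemistry of insertion of A5 and its self-trimerisation are open. C10 ends sp2, so the trans fusion is not set. C8 arrives without oxygen, and oxidation of the alkenyl boronate would place a ketone at C9 instead of C8, so a redox transposition is needed. A4 needs a separate asymmetric synthesis.
- Comparison: on bonds formed per step (three against two) and on waste this alternative is the better. On closeness to precedent it is also somewhat better. On oxygenation at C9 it is the equal. On stereocentres set (one against four), on the C8/C9 oxidation pattern and on the number of steps after the key step it is behind.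

Alternative 3: The cut is biosynthetic: C6–C7 (ten-membered ring) and C5–C10 are disconnected back to (2E,6E)-farnesyl diphosphate A7. Forward, aristolochene synthase with its magnesium cofactor ionises A7, closes the ten-membered ring and then the decalin, shifts hydride from C5 to C4 and methyl from C10 to C5, and loses a C9 proton to give (+)-aristolochene A8.
- In its favour: this is the proven reaction of the enzyme. One step gives the whole carbon skeleton with the C4 and C5 methyls in the same absolute sense as in 27, and it can be run in an engineered microbe.
- Against it here: A8 carries no oxygen. C3 is an unactivated methylene that would need a regio- and stereoselective C–H hydroxylation. The C9=C10 alkene has to become 9α-OH, 10α-H with a C8 ketone. The isopropenyl group has to move into conjugation, which should be easy once C8 is a ketone. The enzyme also has to be produced and supplied with A7.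
- Comparison: on certainty and on skeleton construction in one step this alternative is the better. On carbon count it is the equal, since both plans have all fifteen carbons at the key step. On oxidation pattern it is far behind, because the chosen chain brings O3 (as the chloroalkene), O8 and O9 into the cyclisation. The total number of steps is hard to predict and would rest on several selective oxidations without a general solution.

Key step: step 8

Remarks on the chemistry:
- Eremophilane numbering is used for the bicyclic compounds; α is the face of H10 and β the face of the C5 methyl.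
- 13 is assumed to react as the free 1,2-dicarbonyl; any hydrate formed during isolation is in equilibrium with it and is not counted separately.
- (S,S)-t-Bu-box stands for 2,2'-(propane-2,2-diyl)bis[(4S)-4-tert-butyl-4,5-dihydro-1,3-oxazole].
- A commercial ketoreductase panel is assumed to contain an enzyme that accepts 15 and gives the 3R alcohol.
- Pyrophoric aluminium alkyls, diazo compounds, tin and mercury reagents are avoided; SeO2 is used only in catalytic amount.

## Route

Step 1
Reactants: 1 5-bromo-2-methylpent-2-ene; 2 1,1-dichloropropene
Product: 4 (6Z)-6-chloro-2-methylocta-2,6-diene, via alkylzinc bromide 3 (not isolated)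
Conditions: Zn, LiCl, THF, 50 °C; then 2, PdCl2(DPEphos) (2 mol%), THF/DMF, 25 °C
Reagents that add atoms: none
Why: Negishi coupling of an alkylzinc with a 1,1-dichloroalkene; zerovalent palladium inserts into the less hindered C–Cl bond trans to the methyl, so the chain ends trans to the methyl and the remaining chlorine cis to it (Z), and the wide-bite-angle ligand suppresses β-hydride elimination and a second coupling.

Step 2
Reactants: 4 (6Z)-6-chloro-2-methylocta-2,6-diene
Product: 5 (2E,6Z)-6-chloro-2-methylocta-2,6-dien-1-ol
Conditions: SeO2 (0.3 equiv), t-BuOOH, salicylic acid (cat.), CH2Cl2, 0 to 20 °C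
Reagents that add atoms: SeO2, O=[Se]=O (catalytic oxygen carrier); tert-butyl hydroperoxide, CC(C)(C)OO
Why: SeO2-catalysed allylic oxidation (ene reaction, then [2,3]-sigmatropic shift) is known to take the E methyl of a gem-dimethyl trisubstituted alkene; the chloroalkene is inductively deactivated toward the electrophilic ene step, so its allylic positions should be spared.

Step 3
Reactants: 5 (2E,6Z)-6-chloro-2-methylocta-2,6-dien-1-ol
Product: 6 (2E,6Z)-1-bromo-6-chloro-2-methylocta-2,6-diene
Conditions: PBr3 (0.4 equiv), Et2O, −10 °C
Reagents that add atoms: phosphorus tribromide, BrP(Br)Br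
Why: Bromination of a primary allylic alcohol through its phosphite ester by SN2 displacement; at low temperature in ether the primary bromide should form without allylic transposition or loss of the E geometry.

Step 4
Reactants: 7 methyl 3-methylbut-2-enoate; 6 (2E,6Z)-1-bromo-6-chloro-2-methylocta-2,6-diene
Product: 9 methyl (4E,8Z)-8-chloro-4-methyl-2-(prop-1-en-2-yl)deca-4,8-dienoate (racemic), via lithium dienolate 8 (not isolated)
Conditions: LiN(iPr)2, THF/DMPU, −78 °C; then 6, −78 to −20 °C
Reagents that add atoms: none
Why: Deconjugative α-alkylation of an ester dienolate: γ-deprotonation gives the extended enolate, which reacts with the primary allylic bromide at its α-carbon by SN2 (forming C6–C7); the new α-centre is racemic and is erased in step 5.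

Step 5
Reactants: 9 methyl (4E,8Z)-8-chloro-4-methyl-2-(prop-1-en-2-yl)deca-4,8-dienoate
Product: 10 methyl (4E,8Z)-8-chloro-4-methyl-2-(propan-2-ylidene)deca-4,8-dienoate
Conditions: NaOMe (0.3 equiv), MeOH, 50 °C
Reagents that add atoms: none
Why: Base-catalysed prototropic isomerisation through the same dienolate moves the isopropenyl double bond into conjugation, where tetrasubstitution and conjugation should both favour it; C6 is not carbonyl-acidified, so the C5=C10 alkene should stay in place, and methoxide matches the methyl ester.

Step 6
Reactants: 10 methyl (4E,8Z)-8-chloro-4-methyl-2-(propan-2-ylidene)deca-4,8-dienoate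
Product: 11 (5E,9Z)-1,9-dichloro-5-methyl-3-(propan-2-ylidene)undeca-5,9-dien-2-one
Conditions: ICH2Cl, MeLi·LiBr, THF, −78 °C; aq. NH4Cl
Reagents that add atoms: chloroiodomethane, ClCI
Why: Carbenoid homologation of an ester: chloromethyllithium, made by iodine–lithium exchange in the presence of the ester, adds once because the tetrahedral adduct persists at −78 °C and collapses to the chloromethyl ketone only on quench; this forms C8–C9 without a cationic intermediate.

Step 7
Reactants: 11 (5E,9Z)-1,9-dichloro-5-methyl-3-(propan-2-ylidene)undeca-5,9-dien-2-one
Product: 13 (5E,9Z)-9-chloro-5-methyl-2-oxo-3-(propan-2-ylidene)undeca-5,9-dienal, via iodomethyl ketone 12 (not isolated)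
Conditions: NaI, DMSO, 20 °C; then NaHCO3, 20 to 35 °C
Reagents that add atoms: dimethyl sulfoxide, CS(C)=O
Why: Finkelstein exchange followed by Kornblum oxidation: the sulfoxide oxygen displaces iodide from the activated α-keto position and bicarbonate eliminates dimethyl sulfide from the alkoxysulfonium salt; C9 reaches the aldehyde level under buffered, non-cationic conditions, so the alkene should not cyclise early.

Step 8
Reactants: 13 (5E,9Z)-9-chloro-5-methyl-2-oxo-3-(propan-2-ylidene)undeca-5,9-dienal
Product: 14 (4R,5S,9S,10R)-9-hydroxyeremophil-7(11)-ene-3,8-dione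
Conditions: [Cu((S,S)-t-Bu-box)(H2O)2](SbF6)2 (20 mol%), H2O (1 equiv), 2,6-di-tert-butylpyridine (1.1 equiv), CH2Cl2, −40 to 0 °C
Reagents that add atoms: water, O
Why: Proposed new method: the square-planar divalent copper centre binds O8 and O9 of 13 as an s-cis five-membered chelate and makes C9 strongly electrophilic; the E alkene attacks through C10 (6-endo chair closure of ring B, charge on tertiary C5), C4 of the Z chloroalkene then takes the C5 cation (6-endo chair closure of ring A, charge on C3 stabilised by chlorine), and water adds to C3 and loses HCl to the hindered pyridine to leave the ketone. The closest known reaction types are carbonyl-ene and Prins additions to glyoxylate-type chelates of bis(oxazoline)–Cu(SbF6)2, acetal-initiated polyene bicyclisations and chloroalkene-terminated cation cyclisations that give cyclohexanones. C9 is set by the ligand: by analogy with glyoxylate chelates the (S,S) ligand should leave the Si face of the aldehyde open (9S), and the chelate keeps O9 anti to C7, that is equatorial. C10 and C5 are set by anti addition across the E alkene in the chair, with C1 (trans to C6 on the alkene) equatorial on ring B, so that H10 and the C5 methyl end trans-diaxial and the fusion trans. C4 is set by the chloroalkene geometry: its methyl is trans to the C2 chain, is therefore born equatorial and cis to the C5 methyl, and can still equilibrate next to the new ketone. The selectivities needed are 6-endo over 5-exo at both alkenes (secured by the tertiary C5 and the chlorine-stabilised C3 cations), cation capture over proton loss (the equatorial chelated oxygen is remote from the allylic hydrogens and the pyridine base does not deprotonate carbenium ions) and catalyst control over background acid catalysis (HCl is buffered as it forms).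

Step 9
Reactants: 14 (4R,5S,9S,10R)-9-hydroxyeremophil-7(11)-ene-3,8-dione
Product: 15 (4R,5S,9S,10R)-9-(triethylsilyloxy)eremophil-7(11)-ene-3,8-dione
Conditions: Et3SiCl, imidazole, DMF, 0 to 20 °C
Reagents that add atoms: chlorotriethylsilane, CC[Si](Cl)(CC)CC
Why: Silylation of the only hydroxyl under mild imidazole catalysis; the weak base should not epimerise the ketol, and the triethylsilyl ether can be removed at the end without base.

Step 10
Reactants: 15 (4R,5S,9S,10R)-9-(triethylsilyloxy)eremophil-7(11)-ene-3,8-dione
Product: 16 (3R,4R,5R,9S,10R)-3-hydroxy-9-(triethylsilyloxy)eremophil-7(11)-en-8-one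
Conditions: ketoreductase (anti-Prelog type, from a commercial panel), NADP+ (cat.), iPrOH, KH2PO4/K2HPO4 buffer pH 7.0, DMSO (10% v/v), 30 °C
Reagents that add atoms: none
Why: Enzymatic carbonyl reduction with cofactor recycling by propan-2-ol; the active site, not the substrate, directs hydride to the β face of C3 (the axial path syn to the C5 methyl that small hydride reagents avoid) and gives the equatorial 3R alcohol, while the hindered, conjugated, α-silyloxy C8 ketone should not be accepted.

Step 11
Reactants: 17 (3S)-pent-1-yn-3-ol
Product: 21 tert-butyl (4S)-4-hydroxyhex-2-ynoate, via silyl ether 18 (not isolated), via lithium acetylide 19 (not isolated), via silylated ynoate 20 (not isolated)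
Conditions: n-BuLi, THF, −78 °C; Me3SiCl; n-BuLi, −78 °C; Boc2O, −78 to −20 °C; 1 M aq. HCl, 0 °C
Reagents that add atoms: di-tert-butyl dicarbonate, CC(C)(C)OC(=O)OC(=O)OC(C)(C)C
Why: C-acylation of a lithium acetylide: transient O-silylation keeps the alkoxide from competing for the dicarbonate, the acetylide attacks it once at low temperature, and dilute acid removes the trimethylsilyl group without touching the tert-butyl ester; the stereocentre is not involved.

Step 12
Reactants: 21 tert-butyl (4S)-4-hydroxyhex-2-ynoate; 22 hex-2-ynoic acid
Product: 23 tert-butyl (4S)-4-(hex-2-ynoyloxy)hex-2-ynoate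
Conditions: DIC, DMAP (5 mol%), CH2Cl2, −20 to 0 °C
Reagents that add atoms: none
Why: Steglich esterification through the O-acylisourea and the acylpyridinium ion; it is run cold and briefly because γ-hydroxy ynoates can isomerise to γ-oxo enoates under amine bases.

Step 13
Reactants: 23 tert-butyl (4S)-4-(hex-2-ynoyloxy)hex-2-ynoate
Product: 24 (4S)-4-(hex-2-ynoyloxy)hex-2-ynoic acid
Conditions: CF3CO2H/CH2Cl2 (1:4), 0 to 20 °C
Reagents that add atoms: none
Why: Acidolysis of a tert-butyl ester by loss of isobutene; the inner propargylic ester cannot ionise at its electron-poor carbinol carbon and should survive.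

Step 14
Reactants: 16 (3R,4R,5R,9S,10R)-3-hydroxy-9-(triethylsilyloxy)eremophil-7(11)-en-8-one; 24 (4S)-4-(hex-2-ynoyloxy)hex-2-ynoic acid
Product: 25 (3R,4R,5R,9S,10R)-8-oxo-9-(triethylsilyloxy)eremophil-7(11)-en-3-yl (4S)-4-(hex-2-ynoyloxy)hex-2-ynoate
Conditions: DIC, DMAP (10 mol%), CH2Cl2, −10 to 0 °C
Reagents that add atoms: none
Why: Steglich esterification of the equatorial 3α alcohol, the only free hydroxyl; the acid has no α-hydrogen, so no ketene path can affect its γ-stereocentre, and the alkynes carry no geometry that could be lost here.

Step 15
Reactants: 25 (3R,4R,5R,9S,10R)-8-oxo-9-(triethylsilyloxy)eremophil-7(11)-en-3-yl (4S)-4-(hex-2-ynoyloxy)hex-2-ynoate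
Product: 26 (3R,4R,5R,9S,10R)-8-oxo-9-(triethylsilyloxy)eremophil-7(11)-en-3-yl (2Z,4S)-4-[(2Z)-hex-2-enoyloxy]hex-2-enoate
Conditions: H2 (1 atm), Pd/CaCO3 poisoned with Pb(OAc)2, quinoline, EtOAc, 0 °C
Reagents that add atoms: none
Why: Semihydrogenation on lead-poisoned palladium: syn delivery of hydrogen to each ynoate gives the Z enoate, the alkynes bind more strongly than the alkenes they form, and the tetrasubstituted enone is too hindered to adsorb; uptake is stopped at two equivalents.

Step 16
Reactants: 26 (3R,4R,5R,9S,10R)-8-oxo-9-(triethylsilyloxy)eremophil-7(11)-en-3-yl (2Z,4S)-4-[(2Z)-hex-2-enoyloxy]hex-2-enoate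
Product: 27 (3R,4R,5R,9S,10R)-9-hydroxy-8-oxoeremophil-7(11)-en-3-yl (2Z,4S)-4-[(2Z)-hex-2-enoyloxy]hex-2-enoate
Conditions: HF·pyridine, pyridine, THF, 0 to 20 °C
Reagents that add atoms: none
Why: Fluoride-driven cleavage of the triethylsilyl ether in a buffered, non-basic medium; without base the Z enoates should not isomerise, the acyl groups should not migrate, and the equatorial ketol should not epimerise.

## Compound list

1 | 5-bromo-2-methylpent-2-ene | CC(C)=CCCBr | starting material
2 | 1,1-dichloropropene | CC=C(Cl)Cl | starting material
3 | (4-methylpent-3-en-1-yl)zinc bromide | CC(C)=CCC[Zn]Br | intermediate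
4 | (6Z)-6-chloro-2-methylocta-2,6-diene | C/C=C(Cl)/CCC=C(C)C | intermediate
5 | (2E,6Z)-6-chloro-2-methylocta-2,6-dien-1-ol | OC/C(C)=C/CC/C(Cl)=C/C | intermediate
6 | (2E,6Z)-1-bromo-6-chloro-2-methylocta-2,6-diene | BrC/C(C)=C/CC/C(Cl)=C/C | intermediate
7 | methyl 3-methylbut-2-enoate | CC(C)=CC(=O)OC | starting material
8 | lithium 1-methoxy-3-methylbuta-1,3-dien-1-olate | [Li]OC(OC)=CC(C)=C | intermediate
9 | methyl (4E,8Z)-8-chloro-4-methyl-2-(prop-1-en-2-yl)deca-4,8-dienoate (racemic at C2) | COC(=O)C(C(C)=C)C/C(C)=C/CC/C(Cl)=C/C | intermediate
10 | methyl (4E,8Z)-8-chloro-4-methyl-2-(propan-2-ylidene)deca-4,8-dienoate | COC(=O)C(=C(C)C)C/C(C)=C/CC/C(Cl)=C/C | intermediate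
11 | (5E,9Z)-1,9-dichloro-5-methyl-3-(propan-2-ylidene)undeca-5,9-dien-2-one | ClCC(=O)C(=C(C)C)C/C(C)=C/CC/C(Cl)=C/C | intermediate
12 | (5E,9Z)-9-chloro-1-iodo-5-methyl-3-(propan-2-ylidene)undeca-5,9-dien-2-one | ICC(=O)C(=C(C)C)C/C(C)=C/CC/C(Cl)=C/C | intermediate
13 | (5E,9Z)-9-chloro-5-methyl-2-oxo-3-(propan-2-ylidene)undeca-5,9-dienal | O=CC(=O)C(=C(C)C)C/C(C)=C/CC/C(Cl)=C/C | intermediate
14 | (4R,5S,9S,10R)-9-hydroxyeremophil-7(11)-ene-3,8-dione (trans-decalin; 9α-OH equatorial, 4β- and 5β-methyl, 10α-H) | O=C1CC[C@H]2[C@H](O)C(=O)C(=C(C)C)C[C@]2(C)[C@H]1C | intermediate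
15 | (4R,5S,9S,10R)-9-(triethylsilyloxy)eremophil-7(11)-ene-3,8-dione | O=C1CC[C@H]2[C@H](O[Si](CC)(CC)CC)C(=O)C(=C(C)C)C[C@]2(C)[C@H]1C | intermediate
16 | (3R,4R,5R,9S,10R)-3-hydroxy-9-(triethylsilyloxy)eremophil-7(11)-en-8-one (3α-OH equatorial) | O[C@@H]1CC[C@H]2[C@H](O[Si](CC)(CC)CC)C(=O)C(=C(C)C)C[C@]2(C)[C@H]1C | intermediate
17 | (3S)-pent-1-yn-3-ol | O[C@H](C#C)CC | starting material
18 | trimethyl{[(3S)-pent-1-yn-3-yl]oxy}silane | C[Si](C)(C)O[C@H](C#C)CC | intermediate
19 | [(3S)-3-(trimethylsilyloxy)pent-1-yn-1-yl]lithium | C[Si](C)(C)O[C@H](C#C[Li])CC | intermediate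
20 | tert-butyl (4S)-4-(trimethylsilyloxy)hex-2-ynoate | C[Si](C)(C)O[C@H](C#CC(=O)OC(C)(C)C)CC | intermediate
21 | tert-butyl (4S)-4-hydroxyhex-2-ynoate | O[C@H](C#CC(=O)OC(C)(C)C)CC | intermediate
22 | hex-2-ynoic acid | CCCC#CC(=O)O | starting material
23 | tert-butyl (4S)-4-(hex-2-ynoyloxy)hex-2-ynoate | CCCC#CC(=O)O[C@H](C#CC(=O)OC(C)(C)C)CC | intermediate
24 | (4S)-4-(hex-2-ynoyloxy)hex-2-ynoic acid | CCCC#CC(=O)O[C@H](C#CC(=O)O)CC | intermediate
25 | (3R,4R,5R,9S,10R)-8-oxo-9-(triethylsilyloxy)eremophil-7(11)-en-3-yl (4S)-4-(hex-2-ynoyloxy)hex-2-ynoate | CCCC#CC(=O)O[C@H](C#CC(=O)O[C@@H]1CC[C@H]2[C@H](O[Si](CC)(CC)CC)C(=O)C(=C(C)C)C[C@]2(C)[C@H]1C)CC | intermediate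
26 | (3R,4R,5R,9S,10R)-8-oxo-9-(triethylsilyloxy)eremophil-7(11)-en-3-yl (2Z,4S)-4-[(2Z)-hex-2-enoyloxy]hex-2-enoate | CCC/C=C\C(=O)O[C@H](/C=C\C(=O)O[C@@H]1CC[C@H]2[C@H](O[Si](CC)(CC)CC)C(=O)C(=C(C)C)C[C@]2(C)[C@H]1C)CC | intermediate
27 | (3R,4R,5R,9S,10R)-9-hydroxy-8-oxoeremophil-7(11)-en-3-yl (2Z,4S)-4-[(2Z)-hex-2-enoyloxy]hex-2-enoate (CNP0170141.1) | CCC/C=C\C(=O)O[C@H](/C=C\C(=O)O[C@@H]1CC[C@H]2[C@H](O)C(=O)C(=C(C)C)C[C@]2(C)[C@H]1C)CC | target

## Step count and risk

Total: 16 steps. Longest linear sequence: 13 steps (steps 1 to 10 and 14 to 16, from 1 and 2 to 27). The side-chain acid 24 takes steps 11 to 13 in parallel.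

Least certain steps:

Step 8 (key step). Three things may go wrong.
- The C5 cation may lose a proton (toward C6, which would give a conjugated dienone, or from the methyl, the ene-type shunt) before the weakly nucleophilic chloroalkene closes ring A.
- The chlorine-stabilised C3 cation may undergo hydride or methyl shifts before water arrives.
- Chloride and acid released at the end may bind the copper centre, slowing turnover and letting an unselective acid-catalysed background reaction erode the facial control.

The fallback separates the two ring closures and uses known reaction types; it sets out from 13 and returns at 14. An anhydrous carbonyl-ene cyclisation of 13, catalysed by the same bis(oxazoline) complex of divalent copper over molecular sieves (a known enantioselective reaction class for 1,2-dicarbonyl enophiles), should close ring B with hydrogen transfer from the C5 methyl. It would give (2S,3R)-3-[(3Z)-3-chloropent-3-en-1-yl]-2-hydroxy-4-methylidene-6-(propan-2-ylidene)cyclohexan-1-one F1; the ligand antipode is chosen for the 3R centre, and the carbinol can settle into the trans-diequatorial arrangement by enolisation. A chloroolefin annulation in formic acid would then protonate the exocyclic methylene, close ring A through the chloroalkene and hydrolyse the chloro cation, giving (4R,5S,9S,10R)-3,8-dioxoeremophil-7(11)-en-9-yl formate F2. Its formate is cleaved with KHCO3 in methanol to 14.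

Step 5. The prototropic equilibrium may stop short of full conversion, or methoxide may add to the hindered enoate, so that the β,γ-isomer is carried forward. The fallback builds the tetrasubstituted enoate by coupling instead of isomerisation; it sets out from 6 and returns at 10. Alkylation of methyl acetoacetate with 6 (K2CO3, acetone) gives methyl (4E,8Z)-2-acetyl-8-chloro-4-methyldeca-4,8-dienoate F3. Enol phosphorylation (NaH, ClP(O)(OEt)2) gives methyl (4E,8Z)-8-chloro-2-[1-(diethoxyphosphoryloxy)ethylidene]-4-methyldeca-4,8-dienoate F4. Substitution with Me2CuLi then gives 10; both β-substituents end as methyl, so the enol phosphate geometry is immaterial.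

Step 2. Oxidation may be sluggish or may continue to the enal, and some attack at the allylic positions of the chloroalkene cannot be excluded; a borohydride wash would return enal to 5 but would not cure poor regioselectivity. The fallback builds the E allylic alcohol by olefination; it sets out from 2 and returns at 5. Negishi coupling of 2 with [2-(1,3-dioxolan-2-yl)ethyl]zinc bromide under the conditions of step 1 gives 2-[(3Z)-3-chloropent-3-en-1-yl]-1,3-dioxolane F5. Aqueous acid releases (4Z)-4-chlorohex-4-enal F6. Wittig reaction with ethyl 2-(triphenylphosphoranylidene)propanoate gives ethyl (2E,6Z)-6-chloro-2-methylocta-2,6-dienoate F7. Reduction with i-Bu2AlH gives 5.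

Step 7. The ketoaldehyde may degrade in warm, basic sulfoxide (aldol-type condensation, hydride shift to the hydroxy acid) or cyclise without control during concentration. The fallback reaches the aldehyde by oxidation of an alcohol under neutral conditions; it sets out from 11 and returns at 13. Displacement with HCO2Cs in DMF gives (5E,9Z)-9-chloro-5-methyl-2-oxo-3-(propan-2-ylidene)undeca-5,9-dien-1-yl formate F8. Methanolysis (NaHCO3, MeOH) gives (5E,9Z)-9-chloro-1-hydroxy-5-methyl-3-(propan-2-ylidene)undeca-5,9-dien-2-one F9. Oxidation with the triacetoxy periodinane DMP, buffered with NaHCO3 in CH2Cl2, gives 13.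

Step 10. The enzyme panel may give poor conversion of this lipophilic, hindered ketone, or hydride delivery to the wrong face. The fallback uses substrate control followed by inversion; it sets out from 15 and returns at 16. LiBH(s-Bu)3 at −78 °C attacks C3 along the equatorial path and should give the axial alcohol (3S,4R,5R,9S,10R)-3-hydroxy-9-(triethylsilyloxy)eremophil-7(11)-en-8-one F10. Mitsunobu reaction with 4-nitrobenzoic acid inverts C3 to (3R,4R,5R,9S,10R)-8-oxo-9-(triethylsilyloxy)eremophil-7(11)-en-3-yl 4-nitrobenzoate F11. Methanolysis with K2CO3 gives 16.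

## Further compounds

F1 | step 8 | (2S,3R)-3-[(3Z)-3-chloropent-3-en-1-yl]-2-hydroxy-4-methylidene-6-(propan-2-ylidene)cyclohexan-1-one | C/C=C(Cl)/CC[C@H]1[C@H](O)C(=O)C(=C(C)C)CC1=C
F2 | step 8 | (4R,5S,9S,10R)-3,8-dioxoeremophil-7(11)-en-9-yl formate | O=C1CC[C@H]2[C@H](OC=O)C(=O)C(=C(C)C)C[C@]2(C)[C@H]1C
F3 | step 5 | methyl (4E,8Z)-2-acetyl-8-chloro-4-methyldeca-4,8-dienoate (racemic at C2) | COC(=O)C(C(C)=O)C/C(C)=C/CC/C(Cl)=C/C
F4 | step 5 | methyl (4E,8Z)-8-chloro-2-[1-(diethoxyphosphoryloxy)ethylidene]-4-methyldeca-4,8-dienoate (enol phosphate geometry immaterial) | COC(=O)C(=C(C)OP(=O)(OCC)OCC)C/C(C)=C/CC/C(Cl)=C/C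
F5 | step 2 | 2-[(3Z)-3-chloropent-3-en-1-yl]-1,3-dioxolane | C/C=C(Cl)/CCC1OCCO1
F6 | step 2 | (4Z)-4-chlorohex-4-enal | C/C=C(Cl)/CCC=O
F7 | step 2 | ethyl (2E,6Z)-6-chloro-2-methylocta-2,6-dienoate | CCOC(=O)/C(C)=C/CC/C(Cl)=C/C
F8 | step 7 | (5E,9Z)-9-chloro-5-methyl-2-oxo-3-(propan-2-ylidene)undeca-5,9-dien-1-yl formate | O=COCC(=O)C(=C(C)C)C/C(C)=C/CC/C(Cl)=C/C
F9 | step 7 | (5E,9Z)-9-chloro-1-hydroxy-5-methyl-3-(propan-2-ylidene)undeca-5,9-dien-2-one | OCC(=O)C(=C(C)C)C/C(C)=C/CC/C(Cl)=C/C
F10 | step 10 | (3S,4R,5R,9S,10R)-3-hydroxy-9-(triethylsilyloxy)eremophil-7(11)-en-8-one (3β-OH axial) | O[C@H]1CC[C@H]2[C@H](O[Si](CC)(CC)CC)C(=O)C(=C(C)C)C[C@]2(C)[C@H]1C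
F11 | step 10 | (3R,4R,5R,9S,10R)-8-oxo-9-(triethylsilyloxy)eremophil-7(11)-en-3-yl 4-nitrobenzoate | O=C(O[C@@H]1CC[C@H]2[C@H](O[Si](CC)(CC)CC)C(=O)C(=C(C)C)C[C@]2(C)[C@H]1C)c1ccc(cc1)[N+](=O)[O-]
A1 | alternative 1 | tert-butyl[(E)-2-{(3R,4R)-4-[(4-methoxybenzyl)oxy]-2,3-dimethylcyclohex-1-en-1-yl}ethenyloxy]dimethylsilane | COc1ccc(CO[C@@H]2CCC(/C=C/O[Si](C)(C)C(C)(C)C)=C(C)[C@H]2C)cc1
A2 | alternative 1 | methyl acrylate | C=CC(=O)OC
A3 | alternative 1 | methyl 3-(4-methoxybenzyloxy)-8-(tert-butyldimethylsilyloxy)-12,13-dinoreremophil-9-en-11-oate | COc1ccc(CO[C@@H]2CCC3=C[C@H](O[Si](C)(C)C(C)(C)C)[C@H](C(=O)OC)C[C@]3(C)[C@H]2C)cc1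
A4 | alternative 2 | 2-[(5R,6R)-5-[(4-methoxybenzyl)oxy]-6,7-dimethyloct-7-en-1-yn-1-yl]-4,4,5,5-tetramethyl-1,3,2-dioxaborolane | COc1ccc(CO[C@H](CCC#CB2OC(C)(C)C(C)(C)O2)[C@H](C)C(C)=C)cc1
A5 | alternative 2 | 2-methylbut-3-yn-2-ol | CC(C)(O)C#C
A6 | alternative 2 | 3-(4-methoxybenzyloxy)-9-(4,4,5,5-tetramethyl-1,3,2-dioxaborolan-2-yl)eremophila-7,9-dien-11-ol | COc1ccc(CO[C@@H]2CCC3=C(B4OC(C)(C)C(C)(C)O4)C=C(C(C)(C)O)C[C@]3(C)[C@H]2C)cc1
A7 | alternative 3 | (2E,6E)-farnesyl diphosphate | CC(C)=CCC/C(C)=C/CC/C(C)=C/COP(=O)(O)OP(=O)(O)O
A8 | alternative 3 | (+)-aristolochene | C1CCC2=CC[C@H](C(C)=C)C[C@]2(C)[C@H]1C
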